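The easy step comes first: target turns into the isomer of the product and back with a relaxation half-life of 0.974 min, far shorter than the 80 min of the run, so at the end the isomer should hold 4.5 times what target holds. In this flask the solid reagent dissolves to give partner, which adds reversibly to starting material, giving target, and to second substrate, giving second product.

starting material 0.15 M; second substrate 0.150 M; solid reagent 0.0750 M; time 80 min

1. why nothing more happens at 80 min, or that something still does (for what has run out or reacted, a solid counts together with what of it has only dissolved) (the partner has run out first / it is still moving / all of the starting material has reacted / forward and back rates have come level)
2. share of the starting material used up at 80 min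
3. target at 80 min, in percent of the starting material charged

- solid reagent is a solid; its amount is given per volume of the solution
- at the start none of the solid reagent is in solution
- the reaction counts as stopped when no species that holds the starting material changes by six tenths of a point or more over the second half of the time
- run time (flask): 80 min

    starting material + partner ⇌ target (K1 = 10.6 M⁻¹, k1 = 0.193 M⁻¹ s⁻¹)
    solid reagent ⇌ partner, rate k2*(cs2 - [partner]) while solid is left; crystals form when [partner] > cs2 (cs2 = 0.074 M, k2 = 0.00711 s⁻¹)
    target ⇌ isomer of the product (K3 = 4.5, k3 = 0.00970 s⁻¹)
    second substrate + partner ⇌ second product (K4 = 19 M⁻¹, k4 = 1.09 M⁻¹ s⁻¹)

Two chemists dispute this flask. The first goes by speed. Second substrate takes partner 5.65 times as fast as starting material does, and the solid charge is 50.0% of each substrate. So partner is the limiting reagent and runs out first, and conversion is 7.52%: kinetic control.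

The second goes by the end state, and I side with her. At its top rate the solid dissolves in 2.38 min, shorter than the run, so the steps can come level: thermodynamic control. Starting material then binds partner into two forms, target and isomer, with a combined constant 58.3 M⁻¹, larger than the 19 M⁻¹ of second substrate.

Multiplying by the solid charge gives the binding number G, 4.37, the ratio of bound to unbound starting material per unit of β, where β is free partner as a fraction of the solid charge. The share left unbound is one over (one plus Gβ). For second substrate the same number is H, 1.43.

Free partner and both bound shares must add up to the solid charge. My trial β of 10.0% gives a sum of 0.958, and the sum rises 7.42 per unit of β. One correction gives β = 10.6%. So my conversion is 31.6%, and target, one part in 5.50 of that, is 5.75%.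

The forecast takes the second side: forward and back rates have come level, conversion 31.6%, target 5.75%, since “80 min is well past equilibrium”.

The simulation gives forward and back rates have come level, conversion 31.6% and target 5.75%. The speed view has its stretch early: in this flask second substrate stands at 83.9% after 8.00 min, below its 86.9% after 80.0 min.

In the neighbour flask with 0.19 M of solid reagent, G becomes 11.1. Its free partner, 0.0332 M, is 17.5% of that charge, so the share of starting material left should be 34.1%. That neighbour flask holds 34.1% of starting material at 80.0 min, a conversion of 65.9%, with target at 12.0% and the isomer of the product, now ahead of both, at 53.9%.

(The numbers come from no measurement; the flask was simulated.)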